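# Total synthesis of CNP0375196.1: (R)-2H-chromene closed by acetyl-activated fluoride displacement

## Analysis of the target

Target 17 is a 2H-chromene. Pyran ring B (O1–C2–C3=C4–C4a–C8a) is fused to benzene ring A, which carries an acetyl group at C6 and a hydroxyl at C7 hydrogen-bonded to that acetyl. The hydroxymethyl arm on C2 is esterified with (E)-ferulic acid. The only stereocentre is the fully substituted C2 (R), bonded to O1, vinylic C3, a methyl group and the acyloxymethyl carbon, so the task is absolute control at one quaternary carbinol centre. The C2–O1 bond is a tertiary, allylic aryl ether: acid can ionise it, and light can open it by reversible oxa-6π ring opening, and either event would racemise C2. The cinnamate ester is labile to base and nucleophiles, there are two phenols, and the methyl ketone is enolisable. The classical chromene syntheses close O1–C2 through a planar ortho-quinone methide or a C2 cation and so give racemic material. The strategy rests on the fact that O1 sits on C8a, para to the C6 acetyl, while the C7 hydroxyl is ortho to it. Both aryl C–O bonds of ring A can therefore be made by displacing fluoride from a 2,4-difluoroacetophenone, the first one by the oxygen of a C2 carbinol bought from the chiral pool, so that no bond at C2 is made or broken.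

## Retrosynthetic reasoning

**Ester last.** Target 17 is traced to its aryl silyl ether 16, and the ester C(acyl)–O bond of 16 is cut to give chromene diol 12 and O-silylated ferulic acid 15, made from ferulic acid 13. The cinnamate is the group least tolerant of the strong bases used to build ring B, so it goes on last. The forward acylation must pick the primary hydroxyl of 12 over the chelated C7 phenol.

**C7 oxygen from fluorine.** Diol 12 comes from its 4-methoxybenzyl ether 11, and the C7–O bond of 11 is cut back to aryl fluoride 9. Fluorine ortho to the acetyl is a latent hydroxyl, so no phenol protecting group is needed. Keeping it as fluorine until ring B is closed leaves ring A as electron-poor as possible for the closure.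

**O1–C8a, the key cut.** Chromene 9 is opened at O1–C8a to the Z-allylic tertiary alcohol 8. Cutting O1–C2 instead would require a C2 cation or an electrocyclisation, and both destroy the stereocentre. Cutting at the aryl carbon leaves C2 as a finished carbinol and asks only for addition–elimination at a fluorinated carbon para to the acetyl. The forward step must use the tertiary alkoxide and must touch only one of the two fluorides.

**Z-alkene from an alkyne.** Alkene 8 comes from aryl alkyne 7 by cis-semi-hydrogenation, and 7 is cut at the C(sp)–C(aryl) bond into terminal alkyne 5 and aryl bromide 6. The two carbons that become C3 and C4 first serve as a coupling handle and then, as the Z-alkene, hold the alkoxide over C8a.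

**Carbinol from the chiral pool.** Alkyne 5 comes from α-hydroxy aldehyde 4 by one-carbon homologation, 4 from diol 3 by oxidation of its primary hydroxyl, and 3 from (R)-2-methylglycidol 1 and 4-methoxybenzyl alcohol 2 by epoxide opening at the CH2 terminus. Opening the epoxide first keeps every intermediate non-volatile and UV-active, whereas the oxidise-first order passes through two low-boiling epoxides. A 4-methoxybenzyl ether is chosen over a silyl ether because a silyl group on the primary oxygen could migrate to the neighbouring tertiary alkoxide during the key step and free a primary alkoxide able to close a seven-membered ring.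

## Alternatives that were turned down

**Alternative 1:** Ring A itself is disconnected, at C5–C6 and C7–C8. In the forward sense dimethyl malonate A2 adds to the β-CH2 of the 2-methylene ketone A1, and the methyl ketone enolate then attacks one ester to close the cyclohexane-1,3-dione A3.
- For it: the reagents are cheap, the annulation is classical and very reliable, and the stereocentre sits untouched in the side chain. The pyran oxygen could later be joined to the dione as a vinylogous ester without breaking the carbinol C–O bond. The key step is safer than the closure of 8.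
- Against it: A3 is far from the target. Ring A must still be dehydrogenated to the resorcinol, the C6 ester turned into a methyl ketone, ring B closed, C3=C4 introduced, and the silyl ether exchanged for the ferulate. The enone A1 is prone to dimerisation, and its silyl ether sits next to a tertiary alkoxide under the annulation base.
- Comparison: the chosen route buys ring A with all four substituent positions already correct in bromide 6 and needs four steps after the key step.

**Alternative 2:** C2–C3 and O1–C2 are cut with C2 as the spiro carbon of a symmetrical dioxane. In the forward sense 1-(5-bromo-2,4-dihydroxyphenyl)ethanone A4 and 2,2-dimethyl-1,3-dioxan-5-one A5 condense under secondary-amine catalysis (aldol condensation, then oxa-Michael addition) to the spirochromanone A6.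
- For it: the bicycle is assembled in one convergent step from two achiral pieces, without any chiral starting material. On that count it is stronger than the chosen route.
- Against it: A6 is achiral. C2 must be created later by an enzyme that distinguishes two enantiotopic hydroxymethyl arms whose environment differs only in ring atoms O1 and C3, so the selectivity is hard to predict. One arm must then be deoxygenated to methyl at a neopentyl-type carbon, C4=O must be reduced and dehydrated, and the bromide converted into acetyl.
- Comparison: the chosen route fixes C2 in step 1 from a chiral-pool epoxide and never puts it at risk. It also has C3=C4 and the acetyl in place before the ring closes.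

**Alternative 3:** Ring A is cut at C4a–C5 and C6–C7. In the forward sense the 1,1,3-trioxygenated diene A7, built on a dihydropyran that already carries C2, undergoes (4+2) cycloaddition with but-3-yn-2-one A8, and loss of silanol aromatises the adduct to chroman A9.
- For it: acetyl and hydroxyl are placed ortho to each other in one step, with regiochemistry set by matched polarity (the nucleophilic diene terminus C4a bonds to the β-carbon of A8), and no strong base is used. This is cleaner than two fluoride displacements.
- Against it: A7 is a hydrolytically fragile bis-silyl ketene acetal. Its chiral pyran precursor needs its own multi-step synthesis. A9 is a chroman, so C3–C4 must be dehydrogenated on an acetyl-deactivated ring, which resists benzylic hydride abstraction.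
- Comparison: the chosen route reaches its key-step substrate 8 in five standard steps and carries C3=C4 from the alkyne.

Key step: step 6

Assumption: commercial (R)-2-methylglycidol is used at the enantiomeric purity supplied; since no later step makes or breaks a bond at the carbinol carbon, that purity should be carried unchanged into 17.

## Route

Step 1
Reactants: 1 (R)-2-methylglycidol; 2 4-methoxybenzyl alcohol
Product: 3 (R)-3-(4-methoxybenzyloxy)-2-methylpropane-1,2-diol
Conditions: 2 (4 equiv), NaH (0.3 equiv), DMF, 60 °C; slow addition of 1
Reagents that add atoms: none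
Why: Base-catalysed SN2 opening of the epoxide at its unsubstituted CH2 by the alkoxide of 2 leaves the bonds at the quaternary carbon untouched, so the configuration of 1 is kept; the Payne rearrangement open to the alkoxide of 1 is degenerate and returns 1 itself. Excess 2 and slow addition should hold back oligomerisation of 1.

Step 2
Reactants: 3 (R)-3-(4-methoxybenzyloxy)-2-methylpropane-1,2-diol
Product: 4 (S)-2-hydroxy-3-(4-methoxybenzyloxy)-2-methylpropanal
Conditions: SO3·pyridine, DMSO, Et3N, CH2Cl2, 0 °C; used crude
Reagents that add atoms: none
Why: Parikh–Doering oxidation converts the primary alcohol to the aldehyde, cannot oxidise the tertiary one and, unlike PhI(OAc)2-based oxidants, does not cleave the 1,2-diol. The aldehyde has no α-hydrogen and cannot epimerise; the descriptor changes to S only because CHO now outranks the ether-bearing CH2.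

Step 3
Reactants: 4 (S)-2-hydroxy-3-(4-methoxybenzyloxy)-2-methylpropanal
Product: 5 (R)-1-(4-methoxybenzyloxy)-2-methylbut-3-yn-2-ol
Conditions: dimethyl (1-diazo-2-oxopropyl)phosphonate, K2CO3, MeOH, 0 °C → rt
Reagents that add atoms: dimethyl (1-diazo-2-oxopropyl)phosphonate, COP(=O)(OC)C(=[N+]=[N-])C(C)=O
Why: Ohira–Bestmann (Seyferth–Gilbert) homologation: methanolysis of the reagent gives the diazomethylphosphonate anion, which adds to the aldehyde; loss of phosphate and N2 gives an alkylidene carbene that rearranges by 1,2-hydrogen shift to the terminal alkyne. The mild carbonate base should tolerate the free tertiary hydroxyl, and the quaternary α-carbon rules out epimerisation.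

Step 4
Reactants: 5 (R)-1-(4-methoxybenzyloxy)-2-methylbut-3-yn-2-ol; 6 1-(5-bromo-2,4-difluorophenyl)ethanone
Product: 7 (R)-1-[2,4-difluoro-5-[3-hydroxy-4-(4-methoxybenzyloxy)-3-methylbut-1-yn-1-yl]phenyl]ethanone
Conditions: Pd(PPh3)2Cl2 (3 mol%), CuI (5 mol%), Et3N, THF, 50 °C, degassed
Reagents that add atoms: none
Why: Sonogashira coupling: the C–Br bond of 6 is the only site for oxidative addition to zerovalent palladium, the electron-poor ring makes that step fast, and tertiary propargylic alcohols couple without protection. Et3N is a non-nucleophilic base, so neither activated fluoride should be displaced.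

Step 5
Reactants: 7 (R)-1-[2,4-difluoro-5-[3-hydroxy-4-(4-methoxybenzyloxy)-3-methylbut-1-yn-1-yl]phenyl]ethanone
Product: 8 (R,Z)-1-[2,4-difluoro-5-[3-hydroxy-4-(4-methoxybenzyloxy)-3-methylbut-1-en-1-yl]phenyl]ethanone
Conditions: H2 (1 atm), Pd/CaCO3 poisoned with Pb(OAc)2 (Lindlar catalyst), quinoline, EtOAc, rt; stopped after 1 equiv H2
Reagents that add atoms: none
Why: Lindlar semi-hydrogenation delivers both hydrogens to one face of the alkyne on the poisoned palladium surface and so should give the Z-alkene. The ketone, the aryl fluorides and the benzyl-type ether are inert under these conditions.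

Step 6
Reactants: 8 (R,Z)-1-[2,4-difluoro-5-[3-hydroxy-4-(4-methoxybenzyloxy)-3-methylbut-1-en-1-yl]phenyl]ethanone
Product: 9 (R)-1-[7-fluoro-2-(4-methoxybenzyloxymethyl)-2-methyl-2H-chromen-6-yl]ethanone
Conditions: NaH (1.2 equiv), THF–DMF (10:1), 0.02 M, 0 °C → rt
Reagents that add atoms: none
Why: NaH gives the tertiary alkoxide (in equilibrium with the unproductive ketone enolate), which adds to the fluorinated carbon that becomes C8a to form a Meisenheimer anion delocalised onto the para acetyl oxygen; loss of fluoride restores the arene and forms O1–C8a. The closest known reaction type is the intramolecular SNAr etherification of alkoxides onto aryl fluorides activated by an ortho or para acyl group, as used for chromans and benzoxazines. Ring B closes as a six-membered ring, 6-exo-trig with respect to C8a=C8, and four of its six atoms (C3, C4, C4a, C8a) are already sp2 and coplanar, so little entropy is lost. No stereocentre is formed: C2 is the carbinol carbon, only its O–H bond is broken, and the R configuration brought in from 1 is retained. The step needs site selectivity between two activated fluorides, and the Z-alkene secures it, because only the fluoride ortho to the tether can be reached while the one ortho to the acetyl lies para to the tether. It also needs the alkoxide to win over enolate chemistry; proton exchange between enolate and alkoxide is fast, closure drains the alkoxide, and high dilution disfavours aldol and intermolecular substitution. A hydride base is used because it cannot itself attack the remaining fluoride, and the 4-methoxybenzyl ether can neither migrate nor cyclise.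

Step 7
Reactants: 9 (R)-1-[7-fluoro-2-(4-methoxybenzyloxymethyl)-2-methyl-2H-chromen-6-yl]ethanone
Product: 11 (R)-1-[7-hydroxy-2-(4-methoxybenzyloxymethyl)-2-methyl-2H-chromen-6-yl]ethanone, via 7-[2-(methylsulfonyl)ethoxy]chromene ether 10 (not isolated)
Conditions: MeSO2CH2CH2OH (2 equiv), NaH (3 equiv), DMF, 0 → 50 °C; aq. NH4Cl
Reagents that add atoms: 2-(methylsulfonyl)ethanol, CS(=O)(=O)CCO
Why: SNAr by the primary alkoxide at C7, ortho to the acetyl, gives ether 10; deprotonation next to the sulfone then expels the phenoxide of 11 by E1cB elimination (a known hydroxide-surrogate method for activated aryl fluorides). The phenoxide is inert to further substitution, and excess alkoxide should capture the methyl vinyl sulfone.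

Step 8
Reactants: 11 (R)-1-[7-hydroxy-2-(4-methoxybenzyloxymethyl)-2-methyl-2H-chromen-6-yl]ethanone
Product: 12 (R)-1-[7-hydroxy-2-(hydroxymethyl)-2-methyl-2H-chromen-6-yl]ethanone
Conditions: DDQ (1.3 equiv), CH2Cl2–pH 7 buffer (10:1), 0 °C → rt, dark
Reagents that add atoms: none
Why: Oxidative cleavage of the 4-methoxybenzyl ether: DDQ abstracts hydride from the electron-rich benzylic position, water adds to the oxocarbenium ion and the hemiacetal collapses to 12. The acetyl-deactivated chelated phenol and the chromene (no hydrogen on C2) should not be oxidised, and no acid is present that could ionise C2–O1.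

Step 9
Reactants: 13 (E)-ferulic acid
Product: 15 (E)-3-[4-(tert-butyldimethylsilyloxy)-3-methoxyphenyl]acrylic acid, via bis-silylated silyl ester 14 (not isolated)
Conditions: TBSCl (2.5 equiv), imidazole, DMF, rt; then AcOH–THF–H2O, rt
Reagents that add atoms: tert-butyldimethylsilyl chloride, CC(C)(C)[Si](C)(C)Cl
Why: Silylation covers both the phenol and the acid; the silyl ester is far more labile than the aryl silyl ether and is hydrolysed selectively by aqueous acetic acid.

Step 10
Reactants: 12 (R)-1-[7-hydroxy-2-(hydroxymethyl)-2-methyl-2H-chromen-6-yl]ethanone; 15 (E)-3-[4-(tert-butyldimethylsilyloxy)-3-methoxyphenyl]acrylic acid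
Product: 16 [(R)-6-acetyl-7-hydroxy-2-methyl-2H-chromen-2-yl]methyl (E)-3-[4-(tert-butyldimethylsilyloxy)-3-methoxyphenyl]acrylate
Conditions: DCC (1.3 equiv), DMAP (0.2 equiv), CH2Cl2, 0 °C → rt
Reagents that add atoms: none
Why: Steglich esterification: DMAP passes the O-acylisourea of 15 on to the primary alcohol as an acylpyridinium ion. The C7 hydroxyl is hydrogen-bonded to and conjugated with the acetyl group and is a much poorer nucleophile, and acyl transfer to oxygen, unlike displacement at the CH2, is only mildly slowed by the adjacent quaternary carbon.

Step 11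
Reactants: 16 [(R)-6-acetyl-7-hydroxy-2-methyl-2H-chromen-2-yl]methyl (E)-3-[4-(tert-butyldimethylsilyloxy)-3-methoxyphenyl]acrylate
Product: 17 [(R)-6-acetyl-7-hydroxy-2-methyl-2H-chromen-2-yl]methyl (E)-3-(4-hydroxy-3-methoxyphenyl)acrylate (CNP0375196.1)
Conditions: Bu4NF (1.1 equiv), AcOH (1.5 equiv), THF, 0 °C, dark
Reagents that add atoms: none
Why: Fluoride cleaves the aryl silyl ether through a pentacoordinate silicate; acetic acid buffers the phenoxide so that the cinnamate ester is neither transesterified nor attacked, and nothing in the step can affect C2.

## Compound list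

1 | (R)-2-methylglycidol | OC[C@]1(C)CO1 | starting material
2 | 4-methoxybenzyl alcohol | COc1ccc(CO)cc1 | starting material
3 | (R)-3-(4-methoxybenzyloxy)-2-methylpropane-1,2-diol | OC[C@](O)(C)COCc1ccc(OC)cc1 | intermediate
4 | (S)-2-hydroxy-3-(4-methoxybenzyloxy)-2-methylpropanal | O=C[C@](O)(C)COCc1ccc(OC)cc1 | intermediate
5 | (R)-1-(4-methoxybenzyloxy)-2-methylbut-3-yn-2-ol | C#C[C@](O)(C)COCc1ccc(OC)cc1 | intermediate
6 | 1-(5-bromo-2,4-difluorophenyl)ethanone | CC(=O)c1cc(Br)c(F)cc1F | starting material
7 | (R)-1-[2,4-difluoro-5-[3-hydroxy-4-(4-methoxybenzyloxy)-3-methylbut-1-yn-1-yl]phenyl]ethanone | CC(=O)c1cc(C#C[C@](O)(C)COCc2ccc(OC)cc2)c(F)cc1F | intermediate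
8 | (R,Z)-1-[2,4-difluoro-5-[3-hydroxy-4-(4-methoxybenzyloxy)-3-methylbut-1-en-1-yl]phenyl]ethanone | CC(=O)c1cc(/C=C\[C@@](C)(O)COCc2ccc(OC)cc2)c(F)cc1F | intermediate
9 | (R)-1-[7-fluoro-2-(4-methoxybenzyloxymethyl)-2-methyl-2H-chromen-6-yl]ethanone | CC(=O)c1cc2C=C[C@](C)(COCc3ccc(OC)cc3)Oc2cc1F | intermediate
10 | (R)-1-[2-(4-methoxybenzyloxymethyl)-2-methyl-7-[2-(methylsulfonyl)ethoxy]-2H-chromen-6-yl]ethanone | CC(=O)c1cc2C=C[C@](C)(COCc3ccc(OC)cc3)Oc2cc1OCCS(C)(=O)=O | intermediate
11 | (R)-1-[7-hydroxy-2-(4-methoxybenzyloxymethyl)-2-methyl-2H-chromen-6-yl]ethanone | CC(=O)c1cc2C=C[C@](C)(COCc3ccc(OC)cc3)Oc2cc1O | intermediate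
12 | (R)-1-[7-hydroxy-2-(hydroxymethyl)-2-methyl-2H-chromen-6-yl]ethanone | CC(=O)c1cc2C=C[C@](C)(CO)Oc2cc1O | intermediate
13 | (E)-ferulic acid | COc1cc(/C=C/C(=O)O)ccc1O | starting material
14 | tert-butyldimethylsilyl (E)-3-[4-(tert-butyldimethylsilyloxy)-3-methoxyphenyl]acrylate | COc1cc(/C=C/C(=O)O[Si](C)(C)C(C)(C)C)ccc1O[Si](C)(C)C(C)(C)C | intermediate
15 | (E)-3-[4-(tert-butyldimethylsilyloxy)-3-methoxyphenyl]acrylic acid | COc1cc(/C=C/C(=O)O)ccc1O[Si](C)(C)C(C)(C)C | intermediate
16 | [(R)-6-acetyl-7-hydroxy-2-methyl-2H-chromen-2-yl]methyl (E)-3-[4-(tert-butyldimethylsilyloxy)-3-methoxyphenyl]acrylate | COc1cc(/C=C/C(=O)OC[C@@]2(C)C=Cc3cc(C(C)=O)c(O)cc3O2)ccc1O[Si](C)(C)C(C)(C)C | intermediate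
17 | [(R)-6-acetyl-7-hydroxy-2-methyl-2H-chromen-2-yl]methyl (E)-3-(4-hydroxy-3-methoxyphenyl)acrylate | COc1cc(/C=C/C(=O)OC[C@@]2(C)C=Cc3cc(C(C)=O)c(O)cc3O2)ccc1O | target

## Step count and least certain steps

Total: 11 steps. Longest linear sequence: 10 steps (steps 1–8, 10, 11); step 9 is a one-step side branch.

**Step 6 (key step).** Deprotonation at the acetyl methyl group instead of the hydroxyl would turn the activating group into an electron-rich enolate, so closure could stall while aldol condensation or intermolecular fluoride displacement takes over. The fallback sets out from 5 and returns at 9, and uses an activating group that cannot enolise. Sonogashira coupling of 5 with commercially available 5-bromo-2,4-difluorobenzonitrile F1 would give (R)-2,4-difluoro-5-[3-hydroxy-4-(4-methoxybenzyloxy)-3-methylbut-1-yn-1-yl]benzonitrile F2. Lindlar semi-hydrogenation would give (R,Z)-2,4-difluoro-5-[3-hydroxy-4-(4-methoxybenzyloxy)-3-methylbut-1-en-1-yl]benzonitrile F3. NaH-mediated closure para to the cyano group would give (R)-7-fluoro-2-(4-methoxybenzyloxymethyl)-2-methyl-2H-chromene-6-carbonitrile F4. Addition of CH3MgBr to the nitrile and brief hydrolysis of the imine with cold dilute HCl would then give 9.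

**Step 7.** The ring oxygen para to the acetyl donates into the positions that must carry the negative charge, so substitution at C7 is slow. That leaves time for the ketone enolate to undergo aldol reaction or Michael addition to the vinyl sulfone released in the elimination stage. The fallback sets out from 9 and returns at 12. Substitution with the sodium alkoxide of 2 (NaH, DMF) would give the neutral bis-ether (R)-1-[7-(4-methoxybenzyloxy)-2-(4-methoxybenzyloxymethyl)-2-methyl-2H-chromen-6-yl]ethanone F5, with no elimination stage and no Michael acceptor. DDQ (2.6 equiv) would then remove both 4-methoxybenzyl groups in one operation and give 12 directly.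

**Step 3.** The free α-hydroxy aldehyde 4 may dimerise or undergo base-induced α-ketol rearrangement faster than it is homologated. The fallback sets out from 1 and returns at 5, and keeps the tertiary oxygen masked as the epoxide. Parikh–Doering oxidation of 1 would give (S)-2-methyloxirane-2-carbaldehyde F6. Ohira–Bestmann homologation would give (R)-2-ethynyl-2-methyloxirane F7. Both are low-boiling and would be carried forward in solution, which is why this order is not the main route. Opening F7 at its CH2 with the sodium alkoxide of 2 in DMF would give 5.

**Step 10.** The primary alcohol next to the quaternary C2 may be acylated slowly, which would allow acylation of the C7 phenol and rearrangement of the O-acylisourea to an N-acylurea to compete. The fallback sets out from 12 and returns at 16, and gives up chemoselective acylation. Acylation of both hydroxyls with excess 15 (DCC, stoichiometric DMAP) would give [(R)-6-acetyl-7-[(E)-3-[4-(tert-butyldimethylsilyloxy)-3-methoxyphenyl]acryloyloxy]-2-methyl-2H-chromen-2-yl]methyl (E)-3-[4-(tert-butyldimethylsilyloxy)-3-methoxyphenyl]acrylate F8. Its C7 aryl ester is an activated ester of an ortho-acetylphenol, and pyrrolidine (1.1 equiv, CH2Cl2, 0 °C) should cleave it selectively to give 16.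

## Further compounds

F1 | step 6 | 5-bromo-2,4-difluorobenzonitrile | N#Cc1cc(Br)c(F)cc1F
F2 | step 6 | (R)-2,4-difluoro-5-[3-hydroxy-4-(4-methoxybenzyloxy)-3-methylbut-1-yn-1-yl]benzonitrile | N#Cc1cc(C#C[C@](O)(C)COCc2ccc(OC)cc2)c(F)cc1F
F3 | step 6 | (R,Z)-2,4-difluoro-5-[3-hydroxy-4-(4-methoxybenzyloxy)-3-methylbut-1-en-1-yl]benzonitrile | N#Cc1cc(/C=C\[C@@](C)(O)COCc2ccc(OC)cc2)c(F)cc1F
F4 | step 6 | (R)-7-fluoro-2-(4-methoxybenzyloxymethyl)-2-methyl-2H-chromene-6-carbonitrile | N#Cc1cc2C=C[C@](C)(COCc3ccc(OC)cc3)Oc2cc1F
F5 | step 7 | (R)-1-[7-(4-methoxybenzyloxy)-2-(4-methoxybenzyloxymethyl)-2-methyl-2H-chromen-6-yl]ethanone | CC(=O)c1cc2C=C[C@](C)(COCc3ccc(OC)cc3)Oc2cc1OCc1ccc(OC)cc1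
F6 | step 3 | (S)-2-methyloxirane-2-carbaldehyde | O=C[C@]1(C)CO1
F7 | step 3 | (R)-2-ethynyl-2-methyloxirane | C#C[C@]1(C)CO1
F8 | step 10 | [(R)-6-acetyl-7-[(E)-3-[4-(tert-butyldimethylsilyloxy)-3-methoxyphenyl]acryloyloxy]-2-methyl-2H-chromen-2-yl]methyl (E)-3-[4-(tert-butyldimethylsilyloxy)-3-methoxyphenyl]acrylate | COc1cc(/C=C/C(=O)OC[C@@]2(C)C=Cc3cc(C(C)=O)c(OC(=O)/C=C/c4ccc(O[Si](C)(C)C(C)(C)C)c(OC)c4)cc3O2)ccc1O[Si](C)(C)C(C)(C)C
A1 | alternative 1 | (R)-7-(tert-butyldimethylsilyloxy)-6-hydroxy-6-methyl-3-methylideneheptan-2-one | CC(=O)C(=C)CC[C@@](C)(O)CO[Si](C)(C)C(C)(C)C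
A2 | alternative 1 | dimethyl malonate | COC(=O)CC(=O)OC
A3 | alternative 1 | methyl 5-[(R)-4-(tert-butyldimethylsilyloxy)-3-hydroxy-3-methylbutyl]-2,4-dioxocyclohexane-1-carboxylate | COC(=O)C1CC(CC[C@@](C)(O)CO[Si](C)(C)C(C)(C)C)C(=O)CC1=O
A4 | alternative 2 | 1-(5-bromo-2,4-dihydroxyphenyl)ethanone | CC(=O)c1cc(Br)c(O)cc1O
A5 | alternative 2 | 2,2-dimethyl-1,3-dioxan-5-one | CC1(C)OCC(=O)CO1
A6 | alternative 2 | 6-bromo-7-hydroxy-2',2'-dimethylspiro[chromane-2,5'-[1,3]dioxan]-4-one | CC1(C)OCC2(CO1)CC(=O)c1cc(Br)c(O)cc1O2
A7 | alternative 3 | (R)-[[6-[2,2-bis(trimethylsilyloxy)ethenyl]-2-methyl-3,4-dihydro-2H-pyran-2-yl]methoxy](tert-butyl)dimethylsilane | C[Si](C)(C)OC(O[Si](C)(C)C)=CC1=CCC[C@](C)(CO[Si](C)(C)C(C)(C)C)O1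
A8 | alternative 3 | but-3-yn-2-one | CC(=O)C#C
A9 | alternative 3 | (R)-1-[2-(tert-butyldimethylsilyloxymethyl)-7-hydroxy-2-methylchroman-6-yl]ethanone | CC(=O)c1cc2CC[C@](C)(CO[Si](C)(C)C(C)(C)C)Oc2cc1O
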